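**Retrosynthetic overview**

1. The target comes from its 3-O-TBS ether 17, which is cut at the central C3′–C4′ σ-bond of the (2E,4E)-dienoate into acrylate 12 (C1′–C3′ on O–C6 of ring A) and alkynol 16 (C4′–C8′, with C4′≡C5′ one oxidation level above the target alkene).
2. Enabling feature: C4′=C5′ is flanked by the fully substituted carbinol C6′ (bulky, no H) and C2′=C3′ is conjugated to the ester carbonyl C1′. One half is therefore a terminal alkyne with fixed hydrometalation regiochemistry and the other an acrylate acceptor; the internal ring alkenes C1=C8a and C7=C8 and the masked C3 ketol should not compete.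
3. Acrylate 12 comes from a C2 silyl dienol ether that masks C2=O while C6=O is reduced under control of the C4a methyl, and then delivers the C3 oxygen by Rubottom oxidation.
4. Ring order: ring A is the six-membered ring of quinone monoketal 1 (desymmetrising Cu-catalysed methyl addition sets C5, then α′-methylation). Ring B is closed second by Robinson annulation with MVK, which sets C4a and gives the C1=C8a–C8=C7 dienone directly.
5. Alkynol 16 comes from (S)-2-methylglycidol by methyl-cuprate epoxide opening, oxidation and Seyferth–Gilbert homologation.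

Key step: step 12

Remark on numbering: bicyclic compounds are named with the locants of the naphthalen-2-one core throughout (C2 ketone carbon, C3, C4, C4a quaternary, C5, C6 ester carbon, C7=C8, C8a=C1); primed locants belong to the octadienoate chain.

Assumption: the sense of induction in step 1 is taken by analogy with dialkylzinc additions to this dienone class; the ligand antipode that delivers (R)-2 is used.

**Route**

Step 1
Reactants: 1 4,4-dimethoxycyclohexa-2,5-dien-1-one
Product: 2 (R)-4,4-dimethoxy-5-methylcyclohex-2-en-1-one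
Conditions: Me2Zn, Cu(OTf)2 (cat.), BINOL/bis(1-phenylethyl)amine phosphoramidite (cat.), toluene, −25 °C; aq. NH4Cl
Reagents that add atoms: dimethylzinc, C[Zn]C
Why: Cu/phosphoramidite-catalysed enantioselective conjugate addition of a dialkylzinc desymmetrises the two homotopic enone arms of the quinone monoketal, the chiral copper complex choosing the face and thereby setting C5 (R), while the less electrophilic mono-enone product should resist a second addition.

Step 2
Reactants: 2 (R)-4,4-dimethoxy-5-methylcyclohex-2-en-1-one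
Product: 3 (5R,6R)-4,4-dimethoxy-5,6-dimethylcyclohex-2-en-1-one
Conditions: LDA, THF, −78 °C; MeI, DMPU, −78 → −20 °C
Reagents that add atoms: iodomethane, CI
Why: Kinetic enolate alkylation is regiospecific because C6 is the only enolisable position (C4 is a ketal); methyl enters anti to the C5 methyl, but this C6 configuration is inconsequential since the centre is re-enolised in step 3.

Step 3
Reactants: 3 (5R,6R)-4,4-dimethoxy-5,6-dimethylcyclohex-2-en-1-one; 4 but-3-en-2-one (MVK)
Product: 6 (4aR,5R)-6,6-dimethoxy-4a,5-dimethyl-4,4a,5,6-tetrahydronaphthalen-2(3H)-one, via Michael adduct 5 (not isolated)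
Conditions: MVK, KOH (cat.), MeOH, 0 °C → rt; then KOH, MeOH, 60 °C
Reagents that add atoms: none
Why: Robinson annulation (base-catalysed Michael addition then intramolecular aldol condensation): the only possible enolate, at C6 of 3, adds to MVK on the face opposite the adjacent C5 methyl, which sets the quaternary centre (future C4a) with the two methyl groups cis, and the methyl ketone then condenses onto the ring carbonyl to close ring B and give the linear C2(=O)–C1=C8a–C8=C7 dienone directly.

Step 4
Reactants: 6 (4aR,5R)-6,6-dimethoxy-4a,5-dimethyl-4,4a,5,6-tetrahydronaphthalen-2(3H)-one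
Product: 7 (4aR,5R)-4a,5-dimethyl-4,4a-dihydronaphthalene-2,6(3H,5H)-dione
Conditions: 10% aq. oxalic acid, THF, 0 °C → rt
Reagents that add atoms: water, O
Why: Acid-catalysed ketal hydrolysis proceeds through a diene-stabilised oxocarbenium ion under conditions mild enough that enolisation toward the hindered C5–H (epimerisation) should not compete, and no stereocentre is formed.

Step 5
Reactants: 7 (4aR,5R)-4a,5-dimethyl-4,4a-dihydronaphthalene-2,6(3H,5H)-dione
Product: 8 (4aR,5R)-2-[(tert-butyldimethylsilyl)oxy]-4a,5-dimethyl-4,4a-dihydronaphthalen-6(5H)-one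
Conditions: TBSOTf, Et3N, CH2Cl2, −78 °C
Reagents that add atoms: tert-butyldimethylsilyl trifluoromethanesulfonate, CC(C)(C)[Si](C)(C)OS(=O)(=O)C(F)(F)F
Why: Regioselective silyl enol ether formation by soft enolisation: only the C2 carbonyl has an accessible α-CH2 (C3), the C6 carbonyl being flanked by the tertiary, neopentyl-type C5–H, so the cross-conjugated C2 silyl dienol ether forms and both masks C2=O for step 6 and arms C3 for step 8.

Step 6
Reactants: 8 (4aR,5R)-2-[(tert-butyldimethylsilyl)oxy]-4a,5-dimethyl-4,4a-dihydronaphthalen-6(5H)-one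
Product: 9 (4aR,5R,6S)-2-[(tert-butyldimethylsilyl)oxy]-4a,5-dimethyl-4,4a,5,6-tetrahydronaphthalen-6-ol
Conditions: DIBAL-H, toluene, −78 °C; aq. Rochelle salt
Reagents that add atoms: none
Why: Chemoselective 1,2-reduction of the only free carbonyl by an aluminium hydride that should enter C6 from the face opposite the pseudo-axial C4a methyl (1,3-relationship), placing the new hydroxyl cis to both methyl groups (6S).

Step 7
Reactants: 9 (4aR,5R,6S)-2-[(tert-butyldimethylsilyl)oxy]-4a,5-dimethyl-4,4a,5,6-tetrahydronaphthalen-6-ol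
Product: 10 (4aR,5R,6S)-2-[(tert-butyldimethylsilyl)oxy]-4a,5-dimethyl-4,4a,5,6-tetrahydronaphthalen-6-yl prop-2-enoate
Conditions: acryloyl chloride, i-Pr2NEt, DMAP (cat.), CH2Cl2, −20 → 0 °C
Reagents that add atoms: acryloyl chloride, C=CC(Cl)=O
Why: DMAP-catalysed O-acylation with an acid chloride under basic conditions that preserve the silyl dienol ether and the acid-labile trienyl C–O bond, so C6 keeps its configuration.

Step 8
Reactants: 10 (4aR,5R,6S)-2-[(tert-butyldimethylsilyl)oxy]-4a,5-dimethyl-4,4a,5,6-tetrahydronaphthalen-6-yl prop-2-enoate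
Product: 12 (3R,4aR,5R,6S)-3-[(tert-butyldimethylsilyl)oxy]-4a,5-dimethyl-2-oxo-2,3,4,4a,5,6-hexahydronaphthalen-6-yl prop-2-enoate, via silyloxy epoxide 11 (not isolated)
Conditions: DMDO, acetone/CH2Cl2, −78 → 0 °C
Reagents that add atoms: dimethyldioxirane, CC1(C)OO1
Why: Rubottom oxidation: the electron-rich C2=C3 enol ether is epoxidised in preference to the acrylate and the other ring alkenes on the face opposite the C4a methyl, and epoxide opening with 1,4-silyl migration gives the α-silyloxy dienone with C3–O trans to the angular methyl (3R, also the equatorial and thermodynamically favoured epimer).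

Step 9
Reactants: 13 (S)-(2-methyloxiran-2-yl)methanol ((S)-2-methylglycidol)
Product: 14 (R)-2-methylbutane-1,2-diol
Conditions: MeMgBr, CuI (cat.), THF, −40 → 0 °C; aq. NH4Cl
Reagents that add atoms: methylmagnesium bromide, C[Mg]Br
Why: Copper-catalysed Grignard opening of the 2,2-disubstituted epoxide at its unsubstituted CH2 terminus leaves the quaternary stereocentre untouched (the descriptor changes from S to R only through the change in substituent priorities).

Step 10
Reactants: 14 (R)-2-methylbutane-1,2-diol
Product: 15 (R)-2-hydroxy-2-methylbutanal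
Conditions: IBX, EtOAc, 75 °C; filter, use crude
Reagents that add atoms: none
Why: IBX oxidation converts the primary hydroxyl of the 1,2-diol into the aldehyde without glycol cleavage and cannot touch the tertiary alcohol; the product has no α-hydrogen and so cannot epimerise.

Step 11
Reactants: 15 (R)-2-hydroxy-2-methylbutanal
Product: 16 (R)-3-methylpent-1-yn-3-ol
Conditions: dimethyl (1-diazo-2-oxopropyl)phosphonate, K2CO3, MeOH, 0 °C → rt
Reagents that add atoms: dimethyl (1-diazo-2-oxopropyl)phosphonate, COP(=O)(OC)C(=[N+]=[N-])C(C)=O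
Why: Seyferth–Gilbert homologation (Ohira–Bestmann variant) turns the non-enolisable aldehyde into the terminal alkyne under mild carbonate base that tolerates the free tertiary alcohol, with the carbinol centre untouched.

Step 12
Reactants: 12 (3R,4aR,5R,6S)-3-[(tert-butyldimethylsilyl)oxy]-4a,5-dimethyl-2-oxo-2,3,4,4a,5,6-hexahydronaphthalen-6-yl prop-2-enoate; 16 (R)-3-methylpent-1-yn-3-ol
Product: 17 (3R,4aR,5R,6S)-3-[(tert-butyldimethylsilyl)oxy]-4a,5-dimethyl-2-oxo-2,3,4,4a,5,6-hexahydronaphthalen-6-yl (2E,4E,6R)-6-hydroxy-6-methylocta-2,4-dienoate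
Conditions: [RuHCl(CO)(PPh3)3] (cat.), 16 (1.5 equiv, slow addition), toluene/DMF, 70 °C
Reagents that add atoms: none
Why: Proposed new method: the Ru–H should add syn across the terminal alkyne of 16 with Ru on the unhindered terminus C4′ (the quaternary carbinol C6′ blocks the other regiochemistry and has no H through which to isomerise), giving an (E)-alkenyl–Ru species that inserts the acrylate C2′=C3′ of 12 at its β-carbon (forming C3′–C4′) and then undergoes syn β-hydride elimination to the (2E)-enoate, regenerating Ru–H in a redox-neutral, fully atom-economical cycle. The closest known reaction types are the Ru–H- and Pd–H-catalysed hydrovinylation (ene–yne coupling) of internal and aryl alkynes with acrylates and the alkenyl Heck reaction; the extension to a terminal tertiary propargylic alcohol and an allylic acrylate is the untested part. No ring is closed and no stereocentre is formed; the two alkene geometries are set by the syn hydrometalation (4′E) and by syn β-hydride elimination from the less strained rotamer (2′E). The step needs cross- over homo-coupling and selection of the acrylate over the dienone alkenes C7=C8/C1=C8a and the allylic C6–O bond: slow addition keeps the alkyne concentration low, the acrylate is the only unhindered electron-poor terminal alkene, and a Ru(II) hydride, unlike Pd(0), should not ionise the allylic ester. The tertiary OH cannot be oxidised and the 3-OTBS group masks the α-ketol against transfer dehydrogenation.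

Step 13
Reactants: 17 (3R,4aR,5R,6S)-3-[(tert-butyldimethylsilyl)oxy]-4a,5-dimethyl-2-oxo-2,3,4,4a,5,6-hexahydronaphthalen-6-yl (2E,4E,6R)-6-hydroxy-6-methylocta-2,4-dienoate
Product: 18 (3R,4aR,5R,6S)-3-hydroxy-4a,5-dimethyl-2-oxo-2,3,4,4a,5,6-hexahydronaphthalen-6-yl (2E,4E,6R)-6-hydroxy-6-methylocta-2,4-dienoate (target)
Conditions: HF·pyridine, pyridine/THF, 0 °C → rt
Reagents that add atoms: none
Why: Fluoride-mediated silyl ether cleavage under buffered, non-basic conditions should remove the secondary TBS group without epimerising the C3 ketol, cleaving the dienoate ester or ionising the tertiary allylic alcohol.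

**Compound list**

1 | 4,4-dimethoxycyclohexa-2,5-dien-1-one | COC1(OC)C=CC(=O)C=C1 | starting material
2 | (R)-4,4-dimethoxy-5-methylcyclohex-2-en-1-one | O=C1C=CC(OC)(OC)[C@H](C)C1 | intermediate
3 | (5R,6R)-4,4-dimethoxy-5,6-dimethylcyclohex-2-en-1-one | O=C1C=CC(OC)(OC)[C@H](C)[C@H]1C | intermediate
4 | but-3-en-2-one (methyl vinyl ketone) | CC(=O)C=C | starting material
5 | Michael adduct, (5R,6R)-4,4-dimethoxy-5,6-dimethyl-6-(3-oxobutyl)cyclohex-2-en-1-one | CC(=O)CC[C@]1(C)[C@@H](C)C(OC)(OC)C=CC1=O | intermediate
6 | (4aR,5R)-6,6-dimethoxy-4a,5-dimethyl-4,4a,5,6-tetrahydronaphthalen-2(3H)-one | COC1(OC)C=CC2=CC(=O)CC[C@]2(C)[C@H]1C | intermediate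
7 | (4aR,5R)-4a,5-dimethyl-4,4a-dihydronaphthalene-2,6(3H,5H)-dione | O=C1C=CC2=CC(=O)CC[C@]2(C)[C@H]1C | intermediate
8 | (4aR,5R)-2-[(tert-butyldimethylsilyl)oxy]-4a,5-dimethyl-4,4a-dihydronaphthalen-6(5H)-one | O=C1C=CC2=CC(O[Si](C)(C)C(C)(C)C)=CC[C@]2(C)[C@H]1C | intermediate
9 | (4aR,5R,6S)-2-[(tert-butyldimethylsilyl)oxy]-4a,5-dimethyl-4,4a,5,6-tetrahydronaphthalen-6-ol | O[C@H]1C=CC2=CC(O[Si](C)(C)C(C)(C)C)=CC[C@]2(C)[C@H]1C | intermediate
10 | (4aR,5R,6S)-2-[(tert-butyldimethylsilyl)oxy]-4a,5-dimethyl-4,4a,5,6-tetrahydronaphthalen-6-yl prop-2-enoate | C=CC(=O)O[C@H]1C=CC2=CC(O[Si](C)(C)C(C)(C)C)=CC[C@]2(C)[C@H]1C | intermediate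
11 | silyloxy epoxide, (2R,3R,4aR,5R,6S)-2-[(tert-butyldimethylsilyl)oxy]-2,3-epoxy-4a,5-dimethyl-2,3,4,4a,5,6-hexahydronaphthalen-6-yl prop-2-enoate (oxirane on the face opposite the C4a methyl) | C=CC(=O)O[C@H]1C=CC2=C[C@]3(O[Si](C)(C)C(C)(C)C)O[C@@H]3C[C@]2(C)[C@H]1C | intermediate
12 | (3R,4aR,5R,6S)-3-[(tert-butyldimethylsilyl)oxy]-4a,5-dimethyl-2-oxo-2,3,4,4a,5,6-hexahydronaphthalen-6-yl prop-2-enoate | C=CC(=O)O[C@H]1C=CC2=CC(=O)[C@H](O[Si](C)(C)C(C)(C)C)C[C@]2(C)[C@H]1C | intermediate
13 | (S)-(2-methyloxiran-2-yl)methanol | C[C@]1(CO)CO1 | starting material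
14 | (R)-2-methylbutane-1,2-diol | CC[C@@](C)(O)CO | intermediate
15 | (R)-2-hydroxy-2-methylbutanal | CC[C@@](C)(O)C=O | intermediate
16 | (R)-3-methylpent-1-yn-3-ol | CC[C@@](C)(O)C#C | intermediate
17 | (3R,4aR,5R,6S)-3-[(tert-butyldimethylsilyl)oxy]-4a,5-dimethyl-2-oxo-2,3,4,4a,5,6-hexahydronaphthalen-6-yl (2E,4E,6R)-6-hydroxy-6-methylocta-2,4-dienoate | CC[C@@](C)(O)/C=C/C=C/C(=O)O[C@H]1C=CC2=CC(=O)[C@H](O[Si](C)(C)C(C)(C)C)C[C@]2(C)[C@H]1C | intermediate
18 | (3R,4aR,5R,6S)-3-hydroxy-4a,5-dimethyl-2-oxo-2,3,4,4a,5,6-hexahydronaphthalen-6-yl (2E,4E,6R)-6-hydroxy-6-methylocta-2,4-dienoate | CC[C@@](C)(O)/C=C/C=C/C(=O)O[C@H]1C=CC2=CC(=O)[C@H](O)C[C@]2(C)[C@H]1C | target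

**Step count and risks**

Total steps: 13. Longest linear sequence: 10 (steps 1–8, 12, 13); the alkynol branch is steps 9–11.

Steps most likely to fail:

1. Step 12 (Proposed new method). The catalyst may be diverted into alkyne oligomerisation through Ru-acetylide or vinylidene species, the propargylic alcohol may dehydrate or rearrange, or the cycle may stall after acrylate insertion. The fallback uses known chemistry, sets out from 16 and returns at 17. Pd-catalysed hydrostannation of 16 (Bu3SnH, cat. PdCl2(PPh3)2, THF, 0 °C) should give (R,E)-3-methyl-1-(tributylstannyl)pent-1-en-3-ol F1. Iododestannylation (I2, CH2Cl2, 0 °C) should give (R,E)-1-iodo-3-methylpent-1-en-3-ol F2. A ligand-free Heck coupling of F2 with acrylate 12 (Pd(OAc)2, Ag2CO3, DMF, rt) should then give 17, with the fast oxidative addition of the vinyl iodide outrunning ionisation of the allylic ester.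

2. Step 6. Hydride may be delivered in conjugate fashion to the cross-conjugated trienone, and the silyl dienol ether may be lost or the electron-rich trienyl carbinol ionised during work-up. The fallback sets out from 7 and returns at 10, with the carbinol formed before any enol ether exists. Dione 7 is deprotonated at C3 (LiHMDS, THF, −78 °C) to the lithium C2-enolate, lithium (4aR,5R)-4a,5-dimethyl-6-oxo-4,4a,5,6-tetrahydronaphthalen-2-olate F3, which masks C2=O in situ while DIBAL-H reduces C6=O. Aqueous work-up should give the robust hydroxy dienone (4aR,5R,6S)-6-hydroxy-4a,5-dimethyl-4,4a,5,6-tetrahydronaphthalen-2(3H)-one F4. Acryloylation (acryloyl chloride, i-Pr2NEt, DMAP) gives (4aR,5R,6S)-4a,5-dimethyl-2-oxo-2,3,4,4a,5,6-hexahydronaphthalen-6-yl prop-2-enoate F5, and soft enolisation (TBSOTf, Et3N, CH2Cl2, −78 °C) gives 10.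

3. Step 3. Under equilibrating base the Michael addition is reversible and may be weakly face-selective at the new quaternary centre, and MVK may polymerise. The fallback sets out from 3 and returns at 6. The kinetic lithium enolate of 3 (LDA, THF, −78 °C) is trapped irreversibly at low temperature by the α-silyl vinyl ketone 3-(trimethylsilyl)but-3-en-2-one to give the α-silyl Michael adduct (5R,6R)-4,4-dimethoxy-5,6-dimethyl-6-[3-oxo-2-(trimethylsilyl)butyl]cyclohex-2-en-1-one F6. KOH/MeOH then removes silicon (giving 5) and effects the aldol condensation to 6.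

**Further compounds**

F1 | step 12 | (R,E)-3-methyl-1-(tributylstannyl)pent-1-en-3-ol | CC[C@@](C)(O)/C=C/[Sn](CCCC)(CCCC)CCCC
F2 | step 12 | (R,E)-1-iodo-3-methylpent-1-en-3-ol | CC[C@@](C)(O)/C=C/I
F3 | step 6 | lithium (4aR,5R)-4a,5-dimethyl-6-oxo-4,4a,5,6-tetrahydronaphthalen-2-olate | [Li+].[O-]C1=CC[C@]2(C)[C@@H](C)C(=O)C=CC2=C1
F4 | step 6 | (4aR,5R,6S)-6-hydroxy-4a,5-dimethyl-4,4a,5,6-tetrahydronaphthalen-2(3H)-one | O[C@H]1C=CC2=CC(=O)CC[C@]2(C)[C@H]1C
F5 | step 6 | (4aR,5R,6S)-4a,5-dimethyl-2-oxo-2,3,4,4a,5,6-hexahydronaphthalen-6-yl prop-2-enoate | C=CC(=O)O[C@H]1C=CC2=CC(=O)CC[C@]2(C)[C@H]1C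
F6 | step 3 | (5R,6R)-4,4-dimethoxy-5,6-dimethyl-6-[3-oxo-2-(trimethylsilyl)butyl]cyclohex-2-en-1-one (both epimers at the silyl-bearing carbon) | CC(=O)C(C[C@]1(C)[C@@H](C)C(OC)(OC)C=CC1=O)[Si](C)(C)C
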